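**Plan**
1. Hardest point: the two (2Z,4S,5S)-4,5-epoxyhex-2-enoyl arms. Their free acid relactonises, and they sit as vinylogous anhydrides on O-2/O-5 of the 1,4-benzoquinone ring next to two free phenols.
2. Cuts: last, the two acyl C1–O(quinone) bonds. In each arm the oxirane O–C4 bond is cut and the oxygen on C5 is re-bonded to C1, giving a six-membered enelactone (4-O-mesyl-osmundalactone) whose C1–C6 are C1–C6 of L-rhamnal. In the core, the two aryl–C3/C6 bonds are cut (double Suzuki coupling).
3. Enabling feature: in each arm the oxygen on C5 and carboxyl C1 face each other across the cis C2=C3 bond, and C4 carries a vicinal C–O bond anti to it. The oxirane oxygen can therefore be parked as the pyranone ring oxygen. This O5–C1 bond is absent from the target; it locks the Z-alkene, masks the acid, and is cleaved in the key step.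
4. Forward: bromanil → dibromodimethoxyquinone → terphenylquinone → atromentin. Separately, di-O-acetyl-L-rhamnal → enelactone acetate → alcohol → mesylate. Then, in one flask, ring switch lactone → oxirane (O5 moves from C1 to C4), activation of the never-protonated carboxylate, and double acyl transfer to atromentin.
5. Stereochemistry: C5 is C5 of L-rhamnose (retained), C4 is C4 of L-rhamnose after one SN2 inversion, and the Z-geometry is that of the pyranone ring. No chiral reagent is used.
6. No protecting group on the core: two equivalents of amine ionise only the two quinone OH groups (vinylogous carboxylic acids), and the phenols stay neutral.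

Key step: step 7

Remark: the SMILES is read as C2-symmetric, with both arms (2Z,4S,5S) and trans-oxiranes. Atromentin numbering (OH on C2/C5, aryl on C3/C6) and hexenoyl numbering C1–C6 are used throughout.

Step 1
Reactants: 1 tetrabromo-1,4-benzoquinone (bromanil)
Product: 2 2,5-dibromo-3,6-dimethoxy-1,4-benzoquinone
Conditions: NaOMe (2 equiv), MeOH, 0 °C → rt
Reagents that add atoms: sodium methoxide, C[O-].[Na+]
Why: Twofold vinylogous addition–elimination of methoxide on the haloquinone, in which the first methoxy group deactivates the carbonyl conjugated to it by vinylogous ester resonance, so the second methoxide enters para to the first and the 2,5-pattern results.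

Step 2
Reactants: 2 2,5-dibromo-3,6-dimethoxy-1,4-benzoquinone; 3 4-methoxyphenylboronic acid (2.4 equiv)
Product: 4 2,5-dimethoxy-3,6-bis(4-methoxyphenyl)-1,4-benzoquinone
Conditions: PdCl2(dppf) (5 mol %), K2CO3, 1,4-dioxane–H2O, 85 °C
Reagents that add atoms: none
Why: Double Suzuki–Miyaura coupling at the two equivalent, electron-poor C–Br bonds, a coupling type known for 2,5-dibromo-3,6-dialkoxyquinones, builds the p-terphenylquinone in one operation without any regiochemical question.

Step 3
Reactants: 4 2,5-dimethoxy-3,6-bis(4-methoxyphenyl)-1,4-benzoquinone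
Product: 5 atromentin (2,5-dihydroxy-3,6-bis(4-hydroxyphenyl)-1,4-benzoquinone)
Conditions: BBr3 (8 equiv), CH2Cl2, −78 °C → rt; then H2O
Reagents that add atoms: none
Why: Boron tribromide ether cleavage removes the two aryl methyl ethers and the two chelated vinylogous methyl esters at once, the quinone is inert to the Lewis acid, and hydrolysis of the borates should give atromentin.

Step 4
Reactants: 6 3,4-di-O-acetyl-L-rhamnal
Product: 7 (5R,6S)-5-acetoxy-6-methyl-5,6-dihydro-2H-pyran-2-one (4-O-acetylosmundalactone, trans)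
Conditions: mCPBA (dried), BF3·OEt2 (cat.), CH2Cl2, −20 °C
Reagents that add atoms: 3-chloroperoxybenzoic acid, O=C(OO)c1cccc(Cl)c1
Why: Lewis-acid peroxidation of a glycal ester, in which BF3 ionises the allylic 3-acetate as in a Ferrier rearrangement, the peracid adds to C1 of the allyloxocarbenium ion, and the anomeric perester fragments to the 2-en-1,5-olide with C4 and C5 untouched.

Step 5
Reactants: 7 (5R,6S)-5-acetoxy-6-methyl-5,6-dihydro-2H-pyran-2-one
Product: 8 (5R,6S)-5-hydroxy-6-methyl-5,6-dihydro-2H-pyran-2-one (osmundalactone)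
Conditions: Novozym 435 (immobilised lipase B of Candida antarctica), n-BuOH, MTBE, 35 °C
Reagents that add atoms: none
Why: Lipase-catalysed alcoholysis of the secondary acetate runs at neutral pH, so the acid- and base-sensitive enelactone should neither open, translactonise nor epimerise, and no stereocenter is touched.

Step 6
Reactants: 8 osmundalactone
Product: 9 (5R,6S)-5-(methanesulfonyloxy)-6-methyl-5,6-dihydro-2H-pyran-2-one
Conditions: Ms2O, pyridine, CH2Cl2, −10 → 0 °C
Reagents that add atoms: methanesulfonic anhydride, CS(=O)(=O)OS(C)(=O)=O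
Why: O-Sulfonylation of the secondary allylic alcohol proceeds with retention at C4, and the chloride-free anhydride with a weak base avoids allylic substitution and elimination.

Step 7
Reactants: 9 (5R,6S)-5-(methanesulfonyloxy)-6-methyl-5,6-dihydro-2H-pyran-2-one (2.2 equiv); 5 atromentin (1 equiv)
Product: 13 atromentin 2,5-bis[(2Z,4S,5S)-4,5-epoxyhex-2-enoate] (target CNP0407724.1), via potassium epoxyhexenoate 10 (not isolated), via trichlorobenzoic mixed anhydride 11 (not isolated), via atromentin bis-ammonium salt 12 (not isolated)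
Conditions: (i) 9, KOSiMe3 (2.0 equiv per 9), THF, −20 → 0 °C; (ii) 2,4,6-Cl3C6H2COCl (2.1 equiv), −30 °C; (iii) 5 + iPr2NEt (2.0 equiv) in DMF, added at −30 °C, → 0 °C; cold pH 5 buffer, Sephadex LH-20
Reagents that add atoms: potassium trimethylsilanolate, C[Si](C)(C)[O-].[K+] (second carboxylate O and K of 10; after O-scrambling in the carboxylate this O can end as the acyl C=O of 13); 2,4,6-trichlorobenzoyl chloride, O=C(Cl)c1c(Cl)cc(Cl)cc1Cl (aroyl group of 11 only); N,N-diisopropylethylamine, CCN(C(C)C)C(C)C (cations of 12 only)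
Why: Silanolate (two per lactone, an organic-soluble O2− equivalent) adds to lactone carbonyl C1 of 9, the O5–C1 bond breaks, a second silanolate strips the silyl ester to the inert carboxylate so that the opening cannot revert, and the freed C5 alkoxide, released antiperiplanar to the equatorial C4–OMs bond, displaces the mesylate. The closest known reaction types are the base-induced conversion of sulfonyloxy lactones into epoxy esters or acids, silanolate cleavage of esters, Yamaguchi mixed-anhydride formation from a carboxylate salt, and O-acylation of hydroxyquinone salts by anhydrides. The only ring closed is the oxirane, by 3-exo-tet SN2 closure. C4 is inverted (4R → 4S) by the backside attack, C5 keeps the L-rhamnose configuration because its C–O bond is never broken, the trans-oxirane follows from the trans lactone, and the Z-alkene is inherited from the six-membered ring. Salt 10 is never protonated, which shuts off relactonisation, and it gives 11, which is attacked only at the unhindered enoyl carbonyl. The step needs selectivity for the two quinone oxygens over the two phenols; this is secured because two equivalents of amine ionise only the vinylogous carboxylic acid OH groups on C2/C5 (pKa about 3–5 against about 10), neutral phenols are inert to 11 without an acyl-transfer catalyst, and trichlorobenzoate is a weaker base than the quinone oxyanion, so the transfer is downhill.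

**Compound list**
1 | tetrabromo-1,4-benzoquinone (bromanil) | O=C1C(Br)=C(Br)C(=O)C(Br)=C1Br | starting material
2 | 2,5-dibromo-3,6-dimethoxy-1,4-benzoquinone | COC1=C(Br)C(=O)C(OC)=C(Br)C1=O | intermediate
3 | 4-methoxyphenylboronic acid | COc1ccc(B(O)O)cc1 | starting material
4 | 2,5-dimethoxy-3,6-bis(4-methoxyphenyl)-1,4-benzoquinone | COC1=C(c2ccc(OC)cc2)C(=O)C(OC)=C(c2ccc(OC)cc2)C1=O | intermediate
5 | atromentin, 2,5-dihydroxy-3,6-bis(4-hydroxyphenyl)-1,4-benzoquinone | OC1=C(c2ccc(O)cc2)C(=O)C(O)=C(c2ccc(O)cc2)C1=O | intermediate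
6 | 3,4-di-O-acetyl-L-rhamnal, (2S,3S,4S)-2-methyl-3,4-dihydro-2H-pyran-3,4-diyl diacetate | C[C@@H]1OC=C[C@H](OC(C)=O)[C@H]1OC(C)=O | starting material
7 | (5R,6S)-5-acetoxy-6-methyl-5,6-dihydro-2H-pyran-2-one | C[C@@H]1OC(=O)C=C[C@H]1OC(C)=O | intermediate
8 | (5R,6S)-5-hydroxy-6-methyl-5,6-dihydro-2H-pyran-2-one (osmundalactone) | C[C@@H]1OC(=O)C=C[C@H]1O | intermediate
9 | (5R,6S)-5-(methanesulfonyloxy)-6-methyl-5,6-dihydro-2H-pyran-2-one | C[C@@H]1OC(=O)C=C[C@H]1OS(C)(=O)=O | intermediate
10 | potassium (2Z)-3-[(2S,3S)-3-methyloxiran-2-yl]prop-2-enoate | C[C@@H]1O[C@H]1/C=C\C(=O)[O-].[K+] | intermediate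
11 | (2Z)-3-[(2S,3S)-3-methyloxiran-2-yl]prop-2-enoic 2,4,6-trichlorobenzoic anhydride | C[C@@H]1O[C@H]1/C=C\C(=O)OC(=O)c2c(Cl)cc(Cl)cc2Cl | intermediate
12 | atromentin 2,5-diolate bis(N,N-diisopropylethylammonium) salt | [O-]C1=C(c2ccc(O)cc2)C(=O)C([O-])=C(c2ccc(O)cc2)C1=O.CC[NH+](C(C)C)C(C)C.CC[NH+](C(C)C)C(C)C | intermediate
13 | 2,5-bis(4-hydroxyphenyl)-3,6-dioxocyclohexa-1,4-diene-1,4-diyl bis{(2Z)-3-[(2S,3S)-3-methyloxiran-2-yl]prop-2-enoate} | C[C@@H]1O[C@H]1/C=C\C(=O)OC1=C(c2ccc(O)cc2)C(=O)C(OC(=O)/C=C\[C@@H]2O[C@H]2C)=C(c2ccc(O)cc2)C1=O | target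

Total step count: 7.
Longest linear sequence: 4 steps (1–2–3–7 or 4–5–6–7).

**Steps most likely to fail**

Step 7. Three processes may interfere:
- During the ring switch, γ-deprotonation at C4 with base-induced elimination may compete with attack at the lactone carbonyl.
- During the union, acyl groups may drift to the phenol oxygens, the activated Z-enoyl unit may isomerise, or the vinylogous anhydride may be hydrolysed on isolation.

The fallback sets out from 9 and 5 and returns at 13. It separates the ring switch from the union and attaches the acyl groups at the hydroquinone oxidation level, where they are ordinary aryl esters; the quinone is restored last.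
- Acyl donor: 9 with LiOH (2 equiv) in THF–H2O at 0 °C, followed by freeze-drying, should give lithium (2Z,4S,5S)-4,5-epoxyhex-2-enoate F1. With 2,4,6-trichlorobenzoyl chloride in THF this gives 11.
- Core: 5 is persilylated (TBSCl, imidazole, DMF) to tetrakis-O-TBS-atromentin F2 and reduced (H2, Pd/C, EtOAc) to tetrakis-O-TBS-leucoatromentin F3.
- Union: F3 is deprotonated (KHMDS, THF, −78 °C) and acylated with 11 to the tetrasilylated leuco diester F4.
- Release: TBAF/AcOH (THF, 0 °C) removes all four silyl groups to the leucoatromentin diester F5. Ag2O in EtOAc then oxidises the para-dihydroxy pair to 13.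
- Regiochemistry: 1,2-shifts of silyl or acyl groups between neighbouring ring oxygens are harmless. The regioisomers equilibrate by the catechol monoester shift, and only the isomer with para-disposed free hydroxy groups can be drained by oxidation.

Step 2. Reductive loss of bromine from the quinone, base attack on the vinylogous ester, or an incomplete second coupling may occur. The fallback sets out from 2 and returns at 4; the coupling is moved to the arene level.
- 2 is reduced (Na2S2O4, THF–H2O) to 2,5-dibromo-3,6-dimethoxybenzene-1,4-diol F6.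
- F6 is methylated (Me2SO4, K2CO3, acetone) to 1,4-dibromo-2,3,5,6-tetramethoxybenzene F7.
- F7 is coupled with 3 (Pd(PPh3)4, aq. Na2CO3, toluene–EtOH, reflux) to 2',3',5',6',4,4''-hexamethoxy-p-terphenyl F8.
- Oxidative demethylation of the central ring of F8 (CAN, MeCN–H2O, 0 °C) gives 4.

Step 5. The lipase may not accept the hindered secondary acetate. Alternatively, the lactone may open and translactonise to the five-membered ring once the 4-OH is free. The fallback sets out from 6 and returns at 9; acetate is exchanged for mesylate on a base-stable glycoside, and the lactone carbonyl is introduced last.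
- Ferrier rearrangement of 6 (EtOH, BF3·OEt2 cat., CH2Cl2) should give ethyl 4-O-acetyl-2,3,6-trideoxy-α-L-erythro-hex-2-enopyranoside F9. Any β-anomer is carried along, since C1 becomes the carbonyl.
- Zemplén deacetylation (NaOMe cat., MeOH) gives ethyl 2,3,6-trideoxy-α-L-erythro-hex-2-enopyranoside F10.
- MsCl/Et3N (CH2Cl2, 0 °C) gives ethyl 4-O-mesyl-2,3,6-trideoxy-α-L-erythro-hex-2-enopyranoside F11.
- Acetal-to-lactone oxidation of F11 (mCPBA, BF3·OEt2, CH2Cl2, −20 → 0 °C) gives 9.

**Further compounds**
F1 | step 7 | lithium (2Z)-3-[(2S,3S)-3-methyloxiran-2-yl]prop-2-enoate | C[C@@H]1O[C@H]1/C=C\C(=O)[O-].[Li+]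
F2 | step 7 | 2,5-bis(tert-butyldimethylsilyloxy)-3,6-bis[4-(tert-butyldimethylsilyloxy)phenyl]-1,4-benzoquinone | CC(C)(C)[Si](C)(C)OC1=C(c2ccc(O[Si](C)(C)C(C)(C)C)cc2)C(=O)C(O[Si](C)(C)C(C)(C)C)=C(c2ccc(O[Si](C)(C)C(C)(C)C)cc2)C1=O
F3 | step 7 | 2,5-bis(tert-butyldimethylsilyloxy)-3,6-bis[4-(tert-butyldimethylsilyloxy)phenyl]benzene-1,4-diol | Oc1c(O[Si](C)(C)C(C)(C)C)c(-c2ccc(O[Si](C)(C)C(C)(C)C)cc2)c(O)c(O[Si](C)(C)C(C)(C)C)c1-c3ccc(O[Si](C)(C)C(C)(C)C)cc3
F4 | step 7 | 2,5-bis(tert-butyldimethylsilyloxy)-3,6-bis[4-(tert-butyldimethylsilyloxy)phenyl]-1,4-phenylene bis[(2Z,4S,5S)-4,5-epoxyhex-2-enoate] | C[C@@H]1O[C@H]1/C=C\C(=O)Oc1c(O[Si](C)(C)C(C)(C)C)c(-c2ccc(O[Si](C)(C)C(C)(C)C)cc2)c(OC(=O)/C=C\[C@@H]2O[C@H]2C)c(O[Si](C)(C)C(C)(C)C)c1-c3ccc(O[Si](C)(C)C(C)(C)C)cc3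
F5 | step 7 | 2,5-dihydroxy-3,6-bis(4-hydroxyphenyl)-1,4-phenylene bis[(2Z,4S,5S)-4,5-epoxyhex-2-enoate] | C[C@@H]1O[C@H]1/C=C\C(=O)Oc1c(O)c(-c2ccc(O)cc2)c(OC(=O)/C=C\[C@@H]2O[C@H]2C)c(O)c1-c3ccc(O)cc3
F6 | step 2 | 2,5-dibromo-3,6-dimethoxybenzene-1,4-diol | COc1c(Br)c(O)c(OC)c(Br)c1O
F7 | step 2 | 1,4-dibromo-2,3,5,6-tetramethoxybenzene | COc1c(Br)c(OC)c(OC)c(Br)c1OC
F8 | step 2 | 2',3',5',6',4,4''-hexamethoxy-1,1':4',1''-terphenyl | COc1ccc(cc1)-c1c(OC)c(OC)c(-c2ccc(OC)cc2)c(OC)c1OC
F9 | step 5 | ethyl 4-O-acetyl-2,3,6-trideoxy-α-L-erythro-hex-2-enopyranoside | C[C@@H]1O[C@@H](OCC)C=C[C@H]1OC(C)=O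
F10 | step 5 | ethyl 2,3,6-trideoxy-α-L-erythro-hex-2-enopyranoside | C[C@@H]1O[C@@H](OCC)C=C[C@H]1O
F11 | step 5 | ethyl 4-O-methanesulfonyl-2,3,6-trideoxy-α-L-erythro-hex-2-enopyranoside | C[C@@H]1O[C@@H](OCC)C=C[C@H]1OS(C)(=O)=O
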